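**Retrosynthetic overview**
- Nirurinetin ← removal of the 5-O-methyl and 7-O-tert-butyl groups from a (2S)-flavanone. C2 and ring B come from an enantioselective conjugate addition of 4-hydroxyphenylboronic acid to a chromone.
- The chromone (rings A and C) ← one thermal operation on a 4-alkenyl-4-hydroxycyclobutenone. Electrocyclic opening and 6π closure build the hexasubstituted ring A, and the phenol so formed closes ring C onto a β-methoxyenone.
- The cyclobutenone ← 3-tert-butoxy-4-prenylcyclobutenedione (di-tert-butyl squarate + prenylbarium reagent) plus a lithiated bis(2-methoxyvinyl) ketone (from 4-methoxybut-3-en-2-one and methyl formate).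
- Ring order: A, then C in the same flask; ring B is bought intact.

Assumption: di-tert-butyl squarate (1) is taken as a purchasable catalogue compound.

**Step 1**
Reactants: 1 3,4-di-tert-butoxycyclobut-3-ene-1,2-dione (di-tert-butyl squarate); 2 1-chloro-3-methylbut-2-ene (prenyl chloride)
Product: 6 3-tert-butoxy-4-(3-methylbut-2-en-1-yl)cyclobut-3-ene-1,2-dione, via prenylbarium chloride 3 (not isolated), via cyclobutenol adduct 4 (not isolated), via adduct trifluoroacetate 5 (not isolated)
Conditions: BaI2, Li, biphenyl, THF, rt; 2, −78 °C; then 1, −78 °C; then (CF3CO)2O, −78 °C to rt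
Reagents that add atoms: none
Why: The allylic barium reagent 3 adds to one squarate carbonyl through its unsubstituted CH2 terminus (linear prenyl, where the magnesium or lithium reagent would give the 1,1-dimethylallyl isomer), and trifluoroacetylation of alkoxide 4 triggers the usual ionisation and alkoxy loss of squarate 1,2-adducts (Liebeskind–Moore cyclobutenedione synthesis) to give dione 6; no stereocenter remains.

**Step 2**
Reactants: 7 (3E)-4-methoxybut-3-en-2-one
Product: 9 (1E,4E)-1,5-dimethoxypenta-1,4-dien-3-one, via sodium formyl enolate 8 (not isolated)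
Conditions: NaOMe, HCO2Me, THF, 0 °C to rt; then Me2SO4, DMF, 0 °C to rt
Reagents that add atoms: methyl formate (COC=O); dimethyl sulfate (COS(=O)(=O)OC)
Why: Crossed Claisen formylation at the only enolisable position of 7 gives enolate 8, which the hard electrophile dimethyl sulfate O-methylates to the symmetrical, non-enolisable bis(β-methoxyvinyl) ketone 9 (both alkenes E after equilibration).

**Step 3**
Reactants: 9 (1E,4E)-1,5-dimethoxypenta-1,4-dien-3-one; 6 3-tert-butoxy-4-(3-methylbut-2-en-1-yl)cyclobut-3-ene-1,2-dione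
Product: 11 3-tert-butoxy-4-[(1E,4E)-1,5-dimethoxy-3-oxopenta-1,4-dien-1-yl]-4-hydroxy-2-(3-methylbut-2-en-1-yl)cyclobut-2-en-1-one (racemic), via vinyllithium 10 (not isolated)
Conditions: LiTMP (2,2,6,6-tetramethylpiperidine, n-BuLi), THF/Et2O, −100 °C, then 9; then 6, −100 to −78 °C; aq NH4Cl at −78 °C
Reagents that add atoms: none
Why: Proposed new method: the vinylic C–H next to OMe and cis to the carbonyl of 9 is removed by the hindered amide with chelation of lithium by the ketone oxygen (closest known reaction: β-lithiation of β-alkoxyacrylic esters and amides), and vinyllithium 10 then adds, as organolithiums normally do, to the more electrophilic carbonyl of 6 (the one next to C–OtBu), which puts OH and the alkenyl group on C4 and prenyl on C2 of 11; the carbinol center is racemic and is destroyed in step 4.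

**Step 4**
Reactants: 11 3-tert-butoxy-4-[(1E,4E)-1,5-dimethoxy-3-oxopenta-1,4-dien-1-yl]-4-hydroxy-2-(3-methylbut-2-en-1-yl)cyclobut-2-en-1-one
Product: 14 7-tert-butoxy-6-hydroxy-5-methoxy-8-(3-methylbut-2-en-1-yl)-4H-chromen-4-one, via dienylketene 12 (not isolated), via acylhydroquinone 13 (not isolated)
Conditions: toluene (0.02 M), Ar, 110 °C, 2 h; then AcOH (5 equiv), 80 °C
Reagents that add atoms: none
Why: Proposed new method: conrotatory 4π opening of 11 (OH rotating outward) gives dienylketene 12, whose 6π electrocyclisation and enolisation (Moore rearrangement of 4-alkenyl-4-hydroxycyclobutenones, known) builds ring A as hydroquinone 13, and the ketene-derived phenol, the only free OH ortho to the acyl group, then adds to the β-methoxyenone and expels methanol (standard chromone closure) to form ring C, so that prenyl, OtBu, OH and OMe end at C8, C7, C6 and C5 with no regiochemical choice; the tandem of the two known events is the new element.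

**Step 5**
Reactants: 14 7-tert-butoxy-6-hydroxy-5-methoxy-8-(3-methylbut-2-en-1-yl)-4H-chromen-4-one; 15 (4-hydroxyphenyl)boronic acid
Product: 16 (2S)-7-tert-butoxy-6-hydroxy-2-(4-hydroxyphenyl)-5-methoxy-8-(3-methylbut-2-en-1-yl)-2,3-dihydro-4H-chromen-4-one
Conditions: Pd(OCOCF3)2 (5 mol %), (R)-t-BuPyOx [(R)-4-tert-butyl-2-(pyridin-2-yl)-4,5-dihydrooxazole] (6 mol %), NH4PF6 (30 mol %), H2O (5 equiv), ClCH2CH2Cl, 60 °C
Reagents that add atoms: none
Why: Palladium-catalysed asymmetric conjugate addition of an arylboronic acid to a chromone (cationic divalent palladium–pyridinooxazoline catalyst, aryl transfer to C2 then protonation of the palladium enolate) creates the only stereocenter; by the facial model that holds for cyclic enones the (R)-ligand should give 2S, which is to be confirmed on the first batch by CD against natural (2S)-flavanones.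

**Step 6**
Reactants: 16 (2S)-7-tert-butoxy-6-hydroxy-2-(4-hydroxyphenyl)-5-methoxy-8-(3-methylbut-2-en-1-yl)-2,3-dihydro-4H-chromen-4-one
Product: 17 nirurinetin, (2S)-5,6,7-trihydroxy-2-(4-hydroxyphenyl)-8-(3-methylbut-2-en-1-yl)-2,3-dihydro-4H-chromen-4-one
Conditions: MgI2·OEt2 (8 equiv), THF, 60 °C, Ar; aq NH4Cl/Na2S2O4
Reagents that add atoms: none
Why: MgI2 chelated between the C4 carbonyl and the peri 5-OMe delivers iodide to the methyl group (chelation-controlled ether cleavage, known for 5-O-methyl-8-prenylflavanones with the prenyl group intact), and the Lewis acid held by the 6-O/7-O pair is expected to ionise the tert-butyl ether with loss of isobutene (the less certain half of the step); the medium is neither basic nor strongly protic, so C2 is not opened to the chalcone and the prenyl group does not cyclise.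

**Compound list**
1 | 3,4-di-tert-butoxycyclobut-3-ene-1,2-dione (di-tert-butyl squarate) | CC(C)(C)OC1=C(OC(C)(C)C)C(=O)C1=O | starting material
2 | 1-chloro-3-methylbut-2-ene (prenyl chloride) | CC(C)=CCCl | starting material
3 | (3-methylbut-2-en-1-yl)barium chloride | CC(C)=CC[Ba]Cl | intermediate
4 | 2,3-di-tert-butoxy-4-hydroxy-4-(3-methylbut-2-en-1-yl)cyclobut-2-en-1-one (racemic; chlorobarium alkoxide in the flask) | CC(C)=CCC1(O)C(OC(C)(C)C)=C(OC(C)(C)C)C1=O | intermediate
5 | 2,3-di-tert-butoxy-1-(3-methylbut-2-en-1-yl)-4-oxocyclobut-2-en-1-yl trifluoroacetate (racemic) | CC(C)=CCC1(OC(=O)C(F)(F)F)C(OC(C)(C)C)=C(OC(C)(C)C)C1=O | intermediate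
6 | 3-tert-butoxy-4-(3-methylbut-2-en-1-yl)cyclobut-3-ene-1,2-dione | CC(C)=CCC1=C(OC(C)(C)C)C(=O)C1=O | intermediate
7 | (3E)-4-methoxybut-3-en-2-one | CO/C=C/C(C)=O | starting material
8 | sodium (1E,4E)-5-methoxy-3-oxopenta-1,4-dien-1-olate | CO/C=C/C(=O)/C=C/[O-].[Na+] | intermediate
9 | (1E,4E)-1,5-dimethoxypenta-1,4-dien-3-one | CO/C=C/C(=O)/C=C/OC | intermediate
10 | [(1E,4E)-1,5-dimethoxy-3-oxopenta-1,4-dien-1-yl]lithium (Li cis to C=O) | CO/C([Li])=C/C(=O)/C=C/OC | intermediate
11 | 3-tert-butoxy-4-[(1E,4E)-1,5-dimethoxy-3-oxopenta-1,4-dien-1-yl]-4-hydroxy-2-(3-methylbut-2-en-1-yl)cyclobut-2-en-1-one (racemic) | CC(C)=CCC1=C(OC(C)(C)C)C(O)(/C(OC)=C\C(=O)/C=C/OC)C1=O | intermediate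
12 | (3Z,5E,8E)-3-tert-butoxy-4-hydroxy-5,9-dimethoxy-2-(3-methylbut-2-en-1-yl)nona-1,3,5,8-tetraene-1,7-dione (dienylketene) | CC(C)=CCC(=C=O)/C(OC(C)(C)C)=C(O)\C(OC)=C/C(=O)/C=C/OC | intermediate
13 | (2E)-1-[4-tert-butoxy-2,5-dihydroxy-6-methoxy-3-(3-methylbut-2-en-1-yl)phenyl]-3-methoxyprop-2-en-1-one | CC(C)=CCc1c(O)c(C(=O)/C=C/OC)c(OC)c(O)c1OC(C)(C)C | intermediate
14 | 7-tert-butoxy-6-hydroxy-5-methoxy-8-(3-methylbut-2-en-1-yl)-4H-chromen-4-one | CC(C)=CCc1c(OC(C)(C)C)c(O)c(OC)c2c(=O)ccoc12 | intermediate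
15 | (4-hydroxyphenyl)boronic acid | OB(O)c1ccc(O)cc1 | starting material
16 | (2S)-7-tert-butoxy-6-hydroxy-2-(4-hydroxyphenyl)-5-methoxy-8-(3-methylbut-2-en-1-yl)-2,3-dihydro-4H-chromen-4-one | CC(C)=CCc1c(OC(C)(C)C)c(O)c(OC)c2c1O[C@H](c1ccc(O)cc1)CC2=O | intermediate
17 | nirurinetin, (2S)-5,6,7-trihydroxy-2-(4-hydroxyphenyl)-8-(3-methylbut-2-en-1-yl)-2,3-dihydro-4H-chromen-4-one | CC(C)=CCc1c(O)c(O)c(O)c2c1O[C@H](c1ccc(O)cc1)CC2=O | target

**Totals**
Total steps: 6. Longest linear sequence: 5 steps (1, 3, 4, 5, 6; the branch through step 2 is also 5).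

**Steps most likely to fail, with fallbacks**

Step 3 (lithiation of ketone 9 and addition). The fallback sets out from 6 and comes back to the route at 14. It replaces the ketone by an acrylamide, a substrate class for which β-lithiation is established, and closes ring C after ring A instead of in the same flask. Methyl (2E)-3-methoxyprop-2-enoate is converted with MeNHOMe·HCl and i-PrMgCl (THF, −20 °C) into (2E)-N,3-dimethoxy-N-methylprop-2-enamide F1. LiN(i-Pr)2 at −95 °C gives the chelated [(1E)-1-methoxy-3-[methoxy(methyl)amino]-3-oxoprop-1-en-1-yl]lithium F2, which adds to 6 and is quenched cold to give (2E)-3-[2-tert-butoxy-1-hydroxy-3-(3-methylbut-2-en-1-yl)-4-oxocyclobut-2-en-1-yl]-N,3-dimethoxy-N-methylprop-2-enamide F3. Heating in toluene (110 °C) rearranges it to 4-tert-butoxy-2,5-dihydroxy-N,6-dimethoxy-N-methyl-3-(3-methylbut-2-en-1-yl)benzamide F4. Excess ethynylmagnesium bromide (THF, 0 °C) then gives 1-[4-tert-butoxy-2,5-dihydroxy-6-methoxy-3-(3-methylbut-2-en-1-yl)phenyl]prop-2-yn-1-one F5, and Et2NH in EtOH at rt closes the neighbouring phenol 6-endo onto the ynone to give chromone 14.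

Step 4 (tandem ring expansion and ring C closure). The fallback sets out from 11 and comes back at 13, which closes to 14. If the open hydroquinone is lost to air or closes poorly, the ring expansion is separated from the ring closure through an isolable quinone. Thermolysis of 11 (toluene, 110 °C) followed by Ag2O/MgSO4 at rt takes crude 13 to 2-tert-butoxy-6-methoxy-5-[(2E)-3-methoxyprop-2-enoyl]-3-(3-methylbut-2-en-1-yl)cyclohexa-2,5-diene-1,4-dione F6, which is purified. Na2S2O4 (EtOAc/H2O, Ar) regenerates clean 13, and AcOH at 80 °C closes it to 14.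

Step 5 (asymmetric arylation of a hindered, electron-rich chromone). The fallback sets out from 14 and comes back at 16. If the chiral catalyst gives low conversion or low ee, stereocontrol by catalysis is given up. The racemic addition of 15 with Pd(OCOCF3)2/2,2'-bipyridine gives 16 together with its mirror image (2R)-7-tert-butoxy-6-hydroxy-2-(4-hydroxyphenyl)-5-methoxy-8-(3-methylbut-2-en-1-yl)-2,3-dihydro-4H-chromen-4-one F7. The two are separated by preparative chromatography on an amylose tris(3,5-dimethylphenylcarbamate) phase, and F7 is set aside.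

**Further compounds**
F1 | step 3 | (2E)-N,3-dimethoxy-N-methylprop-2-enamide | CO/C=C/C(=O)N(C)OC
F2 | step 3 | [(1E)-1-methoxy-3-[methoxy(methyl)amino]-3-oxoprop-1-en-1-yl]lithium | CO/C([Li])=C/C(=O)N(C)OC
F3 | step 3 | (2E)-3-[2-tert-butoxy-1-hydroxy-3-(3-methylbut-2-en-1-yl)-4-oxocyclobut-2-en-1-yl]-N,3-dimethoxy-N-methylprop-2-enamide (racemic) | CC(C)=CCC1=C(OC(C)(C)C)C(O)(/C(OC)=C\C(=O)N(C)OC)C1=O
F4 | step 3 | 4-tert-butoxy-2,5-dihydroxy-N,6-dimethoxy-N-methyl-3-(3-methylbut-2-en-1-yl)benzamide | CC(C)=CCc1c(O)c(C(=O)N(C)OC)c(OC)c(O)c1OC(C)(C)C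
F5 | step 3 | 1-[4-tert-butoxy-2,5-dihydroxy-6-methoxy-3-(3-methylbut-2-en-1-yl)phenyl]prop-2-yn-1-one | CC(C)=CCc1c(O)c(C(=O)C#C)c(OC)c(O)c1OC(C)(C)C
F6 | step 4 | 2-tert-butoxy-6-methoxy-5-[(2E)-3-methoxyprop-2-enoyl]-3-(3-methylbut-2-en-1-yl)cyclohexa-2,5-diene-1,4-dione | CC(C)=CCC1=C(OC(C)(C)C)C(=O)C(OC)=C(C(=O)/C=C/OC)C1=O
F7 | step 5 | (2R)-7-tert-butoxy-6-hydroxy-2-(4-hydroxyphenyl)-5-methoxy-8-(3-methylbut-2-en-1-yl)-2,3-dihydro-4H-chromen-4-one | CC(C)=CCc1c(OC(C)(C)C)c(O)c(OC)c2c1O[C@@H](c1ccc(O)cc1)CC2=O
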